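The carbocycle (C4a–C5–C6–C7–C8–C8a; isochromene numbering with O2, C1, C3–C8a) holds a tertiary α-ketol, C6(=O)–C7(O)(CH3), flanked by the C8 ketone. Opening the C6–C7 bond as a crossed benzoin leads back to a monocyclic dihydropyran that carries an exocyclic enal (C4a=C5–C6HO) next to a 2-oxopropanoyl group (C8, C7) on the enol-ether carbon C8a. A chiral triazolylidene carbene turns the C6 aldehyde into an acyl anion equivalent, closes the carbocycle onto the C7 ketone and sets the C7 stereocentre under catalyst control. The pyran, with C3 from (R)-pent-4-yn-2-ol, is assembled from a hydroxy ynal and an enaminone; oleoylation completes the route.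

Key step: step 5

Assumption: the sense of induction of the aminoindanol-derived triazolium precatalyst on this substrate has to be fixed by experiment; both antipodes are accessible, and the one that delivers the 7R ketol is meant in step 5.

Remark: 6 and 7 are expected as interconverting E/Z mixtures about the exocyclic C4a=C5 bond and are drawn without a descriptor for it.

Step 1
Reactants: 1 (R)-pent-4-yn-2-ol
Product: 2 (R)-5-hydroxyhex-2-ynal
Conditions: n-BuLi (2.1 equiv), THF, −78 °C; DMF (3 equiv), −78 °C to rt; inverse quench into aq. KH2PO4/MTBE, 0 °C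
Reagents that add atoms: N,N-dimethylformamide, CN(C)C=O
Why: Double deprotonation gives the alkoxide–acetylide dianion, whose carbon terminus is formylated by DMF (acetylide formylation), and the buffered inverse quench frees the ynal without conjugate addition of the amine; the carbinol stereocentre is untouched.

Step 2
Reactants: 3 3,3-dimethoxybutan-2-one
Product: 4 (E)-1-(dimethylamino)-4,4-dimethoxypent-1-en-3-one
Conditions: DMF-DMA (1.5 equiv), neat, 100 °C, MeOH distilled off
Reagents that add atoms: N,N-dimethylformamide dimethyl acetal, COC(OC)N(C)C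
Why: Aminomethylenation (enaminone formation) of the only enolisable methyl group by the amide acetal, with the ketal inert under these neutral conditions.

Step 3
Reactants: 2 (R)-5-hydroxyhex-2-ynal; 4 (E)-1-(dimethylamino)-4,4-dimethoxypent-1-en-3-one
Product: 6 2-[(2R)-5-(2,2-dimethoxypropanoyl)-2-methyl-2,3-dihydro-4H-pyran-4-ylidene]acetaldehyde (E/Z mixture), via aminodienal Michael adduct 5 (not isolated)
Conditions: AcOH/toluene (1:5), 50 °C, slow N2 sweep
Reagents that add atoms: none
Why: Bohlmann–Rahtz-type conjugate addition of the enaminone α-carbon to the ynal β-carbon forms the C8a–C4a bond to give 5, and acid-promoted addition–elimination of the secondary hydroxyl at the aminomethylene carbon (the enaminone-to-pyranone closure known from chromone synthesis) then expels dimethylamine and closes the dihydropyran ring without touching C3.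

Step 4
Reactants: 6 2-[(2R)-5-(2,2-dimethoxypropanoyl)-2-methyl-2,3-dihydro-4H-pyran-4-ylidene]acetaldehyde
Product: 7 2-[(2R)-2-methyl-5-(2-oxopropanoyl)-2,3-dihydro-4H-pyran-4-ylidene]acetaldehyde (E/Z mixture)
Conditions: 2 M aq. HCl, THF, 0 °C to rt
Reagents that add atoms: water, O
Why: Acid-catalysed ketal hydrolysis unmasks the C7 ketone, while the ring enol ether should survive as a vinylogous ester and the protonated dienal merely equilibrates its E/Z isomers.

Step 5
Reactants: 7 2-[(2R)-2-methyl-5-(2-oxopropanoyl)-2,3-dihydro-4H-pyran-4-ylidene]acetaldehyde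
Product: 8 (3R,7R)-7-hydroxy-3,7-dimethyl-3,4-dihydro-6H-isochromene-6,8(7H)-dione
Conditions: aminoindanol-derived triazolium salt [(5aS,10bR)- or (5aR,10bS)-2-(pentafluorophenyl)-5a,10b-dihydro-4H,6H-indeno[2,1-b][1,2,4]triazolo[4,3-d][1,4]oxazin-2-ium tetrafluoroborate, 15 mol%], Et3N (15 mol%), toluene, 4 Å MS, rt
Reagents that add atoms: none
Why: The triazolylidene freed from the salt adds to the C6 aldehyde, proton transfer gives the enaminol (acyl anion equivalent), and its C6 attacks the C7 carbonyl of the 1,2-diketone; collapse of the adduct releases the carbene and leaves the C6 ketone and the C7 tertiary alcohol, an intramolecular crossed aldehyde–ketone benzoin whose closest precedent is the triazolium-catalysed enantioselective closure of keto aldehydes to six-membered tertiary α-ketols. The carbocycle C4a–C5–C6–C7–C8–C8a closes in a 6-exo-trig mode. The new C7 stereocentre is set by the chiral carbene, which should expose the Re face of the C7 carbonyl to C6 (7R); the remote C3 centre exerts little bias, so control rests on the catalyst. Selectivity for C7 over C8 follows from C8 being a deactivated vinylogous-ester carbonyl whose attack would give a five-membered ring, and acyl-anion rather than homoenolate reactivity is favoured by the fully substituted β-carbon C4a, the electron-poor N-aryl group and the aprotic medium. Only the Z enal (formyl cis to C8a) can cyclise; reversible 1,6-addition of the carbene or the amine at C1 should interconvert the alkene isomers, so that the mixture drains through the Z form.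

Step 6
Reactants: 8 (3R,7R)-7-hydroxy-3,7-dimethyl-3,4-dihydro-6H-isochromene-6,8(7H)-dione; 9 oleoyl chloride [(9Z)-octadec-9-enoyl chloride]
Product: 10 (3R,7R)-3,7-dimethyl-6,8-dioxo-3,4,7,8-tetrahydro-6H-isochromen-7-yl (9Z)-octadec-9-enoate (CNP0252548.1)
Conditions: Et3N (2 equiv), DMAP (0.2 equiv), CH2Cl2, 0 °C to rt
Reagents that add atoms: none
Why: DMAP-catalysed acylation (acyl transfer through the N-acylpyridinium ion) esterifies the tertiary C7 hydroxyl without touching either stereocentre or the Z alkene of the acyl chain.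

Compound list

1 | (R)-pent-4-yn-2-ol | C[C@@H](O)CC#C | starting material
2 | (R)-5-hydroxyhex-2-ynal | C[C@@H](O)CC#CC=O | intermediate
3 | 3,3-dimethoxybutan-2-one | CC(=O)C(C)(OC)OC | starting material
4 | (E)-1-(dimethylamino)-4,4-dimethoxypent-1-en-3-one | CN(C)/C=C/C(=O)C(C)(OC)OC | intermediate
5 | 4-[(dimethylamino)methylidene]-3-[(2R)-2-hydroxypropyl]-6,6-dimethoxy-5-oxohept-2-enal (alkene isomer mixture, not isolated) | C[C@@H](O)CC(=CC=O)C(=CN(C)C)C(=O)C(C)(OC)OC | intermediate
6 | 2-[(2R)-5-(2,2-dimethoxypropanoyl)-2-methyl-2,3-dihydro-4H-pyran-4-ylidene]acetaldehyde (E/Z mixture) | C[C@@H]1CC(=CC=O)C(C(=O)C(C)(OC)OC)=CO1 | intermediate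
7 | 2-[(2R)-2-methyl-5-(2-oxopropanoyl)-2,3-dihydro-4H-pyran-4-ylidene]acetaldehyde (E/Z mixture) | C[C@@H]1CC(=CC=O)C(C(=O)C(C)=O)=CO1 | intermediate
8 | (3R,7R)-7-hydroxy-3,7-dimethyl-3,4-dihydro-6H-isochromene-6,8(7H)-dione | C[C@@H]1CC2=CC(=O)[C@@](C)(O)C(=O)C2=CO1 | intermediate
9 | oleoyl chloride, (9Z)-octadec-9-enoyl chloride | CCCCCCCC/C=C\CCCCCCCC(=O)Cl | starting material
10 | (3R,7R)-3,7-dimethyl-6,8-dioxo-3,4,7,8-tetrahydro-6H-isochromen-7-yl (9Z)-octadec-9-enoate | CCCCCCCC/C=C\CCCCCCCC(=O)O[C@]1(C)C(=O)C=C2C[C@@H](C)OC=C2C1=O | target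

Total step count: 6. Longest linear sequence: 5 steps (steps 1, 3, 4, 5, 6).

Steps most likely to fail

Step 5 (key ring closure). Several processes can go wrong:
- The carbene may fail to engage the electron-rich, vinylogous-formate-type aldehyde.
- Protonation of the conjugated enaminol at C4a may divert it into the homoenolate/redox manifold.
- Acetyl transfer from the 1,2-diketone may consume the catalyst.
- Supply of the Z enal may be slow.
- Facial selectivity at C7 may be modest.
- Base-induced β-elimination of the ring oxygen from the γ-deprotonated enal would erode C3, which is why a weak amine base is specified.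

The fallback sets out from 7 and comes back at 8 by a reductive closure of the same bond. Treatment of 7 with SmI2 (2.2 equiv, THF, −78 °C) should reduce the 1,2-diketone to its samarium enediolate (or the aldehyde to its ketyl). Addition across C6/C7 would then give (3R,7R)-6,7-dihydroxy-3,7-dimethyl-3,4,6,7-tetrahydro-8H-isochromen-8-one F1 together with its C7 epimer. MnO2 (CH2Cl2, rt) then oxidises the allylic C6 carbinol, and the 7R ketol 8 is separated from its 7S diastereomer by chromatography. Catalyst control at C7 is given up in this variant.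

Step 3 (pyran assembly). Three processes can go wrong:
- The enaminone and the ynal may combine by [2+2] cycloaddition and ring opening, which inserts the alkyne into the enaminone C=C bond instead of giving the simple conjugate adduct.
- The hydroxyl may close onto the aldehyde terminus C6 instead of C1, which after loss of water and hydrolysis puts the ring oxygen on the wrong carbon.
- The hydroxy ynal may oligomerise.

The fallback sets out from 2, fixes the O2–C1 bond first and comes back at 7:
- Acetalisation of 2 (HC(OEt)3, EtOH, PPTS) gives (R)-6,6-diethoxyhex-4-yn-2-ol F2.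
- Methyl 2,2-dimethoxypropanoate is converted with MeNH(OMe)·HCl/i-PrMgCl into N-methoxy-N-methyl-2,2-dimethoxypropanamide F3, and ethynylmagnesium bromide (THF, 0 °C) then gives 4,4-dimethoxypent-1-yn-3-one F4.
- PMe3-catalysed oxa-Michael addition of F2 to F4 (CH2Cl2, 0 °C) should give (E)-1-{[(2R)-6,6-diethoxyhex-4-yn-2-yl]oxy}-4,4-dimethoxypent-1-en-3-one F5.
- α-Iodination (I2, pyridine, CH2Cl2) gives (Z)-1-{[(2R)-6,6-diethoxyhex-4-yn-2-yl]oxy}-2-iodo-4,4-dimethoxypent-1-en-3-one F6.
- Reductive 6-exo-dig carbopalladation (Pd(PPh3)4, HCO2Na, DMF, 80 °C) closes the ring to 1-[(2R,4E)-4-(2,2-diethoxyethylidene)-2-methyl-3,4-dihydro-2H-pyran-5-yl]-2,2-dimethoxypropan-1-one F7.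
- Aqueous HCl in THF cleaves the acetal and the ketal together and equilibrates the alkene, giving 7.

Step 4 (ketal hydrolysis). The α-keto ketal may hydrolyse sluggishly and call for stronger acid. Under aqueous acid the enol ether may then be hydrated, the ring opened, and the hydroxyl re-closed on the C6 aldehyde terminus (transposition of the ring oxygen).

The fallback sets out from 2, carries C7 at the carbinol level and comes back at 7:
- 3-Hydroxybutan-2-one is silylated (TBSCl, imidazole, DMF) to 3-[(tert-butyldimethylsilyl)oxy]butan-2-one F8.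
- DMF-DMA (100 °C) gives (E)-4-[(tert-butyldimethylsilyl)oxy]-1-(dimethylamino)pent-1-en-3-one F9.
- Reaction of F9 with 2 under the conditions of step 3 should pass through 6-[(tert-butyldimethylsilyl)oxy]-4-[(dimethylamino)methylidene]-3-[(2R)-2-hydroxypropyl]-5-oxohept-2-enal F10 and give 2-[(2R)-5-{2-[(tert-butyldimethylsilyl)oxy]propanoyl}-2-methyl-2,3-dihydro-4H-pyran-4-ylidene]acetaldehyde F11.
- HF·pyridine (THF, 0 °C) frees 2-[(2R)-5-(2-hydroxypropanoyl)-2-methyl-2,3-dihydro-4H-pyran-4-ylidene]acetaldehyde F12.
- Oxidation with the triacetoxy periodinane DMP (CH2Cl2, NaHCO3) gives 7.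

The silyloxy-bearing carbon is used as an epimer mixture, since it ends as a carbonyl.

Further compounds

F1 | step 5 | (3R,7R)-6,7-dihydroxy-3,7-dimethyl-3,4,6,7-tetrahydro-8H-isochromen-8-one (C6 epimer mixture) | C[C@@H]1CC2=CC(O)[C@@](C)(O)C(=O)C2=CO1
F2 | step 3 | (R)-6,6-diethoxyhex-4-yn-2-ol | C[C@@H](O)CC#CC(OCC)OCC
F3 | step 3 | N-methoxy-N-methyl-2,2-dimethoxypropanamide | CON(C)C(=O)C(C)(OC)OC
F4 | step 3 | 4,4-dimethoxypent-1-yn-3-one | C#CC(=O)C(C)(OC)OC
F5 | step 3 | (E)-1-{[(2R)-6,6-diethoxyhex-4-yn-2-yl]oxy}-4,4-dimethoxypent-1-en-3-one | C[C@H](CC#CC(OCC)OCC)O/C=C/C(=O)C(C)(OC)OC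
F6 | step 3 | (Z)-1-{[(2R)-6,6-diethoxyhex-4-yn-2-yl]oxy}-2-iodo-4,4-dimethoxypent-1-en-3-one | C[C@H](CC#CC(OCC)OCC)O/C=C(\I)C(=O)C(C)(OC)OC
F7 | step 3 | 1-[(2R,4E)-4-(2,2-diethoxyethylidene)-2-methyl-3,4-dihydro-2H-pyran-5-yl]-2,2-dimethoxypropan-1-one | C[C@@H]1C/C(=C\C(OCC)OCC)C(C(=O)C(C)(OC)OC)=CO1
F8 | step 4 | 3-[(tert-butyldimethylsilyl)oxy]butan-2-one | CC(O[Si](C)(C)C(C)(C)C)C(C)=O
F9 | step 4 | (E)-4-[(tert-butyldimethylsilyl)oxy]-1-(dimethylamino)pent-1-en-3-one | CC(O[Si](C)(C)C(C)(C)C)C(=O)/C=C/N(C)C
F10 | step 4 | 6-[(tert-butyldimethylsilyl)oxy]-4-[(dimethylamino)methylidene]-3-[(2R)-2-hydroxypropyl]-5-oxohept-2-enal | C[C@@H](O)CC(=CC=O)C(=CN(C)C)C(=O)C(C)O[Si](C)(C)C(C)(C)C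
F11 | step 4 | 2-[(2R)-5-{2-[(tert-butyldimethylsilyl)oxy]propanoyl}-2-methyl-2,3-dihydro-4H-pyran-4-ylidene]acetaldehyde | C[C@@H]1CC(=CC=O)C(C(=O)C(C)O[Si](C)(C)C(C)(C)C)=CO1
F12 | step 4 | 2-[(2R)-5-(2-hydroxypropanoyl)-2-methyl-2,3-dihydro-4H-pyran-4-ylidene]acetaldehyde | C[C@@H]1CC(=CC=O)C(C(=O)C(C)O)=CO1
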